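The benzene ring has oxygen on C6 and C7a on either side of C7–H, and adjacent carbon groups on C4 (styryl) and C5 (prenyl). This is the pattern of a 1,3-dioxygenated diene C6=C7–C7a=C3a joined to an alkynoate C4≡C5 (benzofuran numbering: O1, C2, C3, C3a, C4–C7, C7a).
Retrosynthetic cuts, in order: the Z-alkene goes back to an alkyne; the prenyl ArCH2–CH= bond is cut (o-quinone methide plus isobutenyl Grignard reagent) and ArCH2 goes back to a C5 ester.
Next C3a–C4 and C5–C6 are cut together ([4+2]), then O1–C7a and C3–C3a of the dihydrofuran, and last the two C–CH3 bonds of the carbinol.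
Forward: the oxygen ring is built first (epoxide opening by acetoacetate dianion, then cyclodehydration) and its enoate becomes a silyl ketene acetal diene. The benzene ring is then closed on that diene with methyl 5-phenylpenta-2,4-diynoate, and the side chains are adjusted last.
Stereochemistry: C2 (S) comes from methyl (S)-glycidate, whose C–O bond is never broken. The Z-alkene comes from syn semi-hydrogenation of the alkyne in the penultimate step.

Key step: step 8

Remark on the chemistry: benzofuran numbering is used for all precursors. The ketene acetal of the diene is drawn Z (silyloxy cis to the ring), as expected from ester-directed deprotonation, and this geometry disappears when C6 becomes aromatic.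

Step 1
Reactants: 1 methyl (2S)-oxirane-2-carboxylate (methyl (S)-glycidate)
Product: 3 2-[(2S)-oxiran-2-yl]propan-2-ol, via oxiranyl methyl ketone 2 (not isolated)
Conditions: MeMgCl (2.2 equiv), THF, −78 → −20 °C; aq NH4Cl
Reagents that add atoms: methylmagnesium chloride, C[Mg]Cl
Why: Double Grignard addition to the ester is much faster at low temperature than attack on the oxirane, the cold quench leaves the epoxy alkoxide no time for Payne rearrangement, and no bond to the stereocentre is touched, so the S configuration is carried into C2.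

Step 2
Reactants: 3 2-[(2S)-oxiran-2-yl]propan-2-ol
Product: 4 triethyl({2-[(2S)-oxiran-2-yl]propan-2-yl}oxy)silane
Conditions: Et3SiCl, imidazole, 4-dimethylaminopyridine (cat.), DMF, rt
Reagents that add atoms: chlorotriethylsilane, CC[Si](Cl)(CC)CC
Why: Standard silylation of a tertiary alcohol under weakly basic conditions that neither open the oxirane nor form the alkoxide needed for Payne rearrangement.

Step 3
Reactants: 4 triethyl({2-[(2S)-oxiran-2-yl]propan-2-yl}oxy)silane; 5 methyl acetoacetate
Product: 7 methyl (6S)-6-hydroxy-7-methyl-3-oxo-7-(triethylsilyloxy)octanoate, via dilithio acetoacetate dianion 6 (not isolated)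
Conditions: 5 (2.0 equiv), LiN(i-Pr)2 (4.1 equiv), THF, 0 °C; then −78 °C, 4 (1.0 equiv), BF3·OEt2 (1.5 equiv); aq NH4Cl
Reagents that add atoms: none
Why: Gamma-alkylation of the acetoacetate dianion by Lewis-acid-assisted SN2 opening of the terminal epoxide at its CH2 carbon forms C3–C3a; at −78 °C the new C2 oxygen stays bound to boron, so O-to-O silyl migration is held back, and the C2–O bond is not broken, so S is retained.

Step 4
Reactants: 7 methyl (6S)-6-hydroxy-7-methyl-3-oxo-7-(triethylsilyloxy)octanoate
Product: 9 methyl (2E)-2-{(5S)-5-[2-(triethylsilyloxy)propan-2-yl]oxolan-2-ylidene}acetate, via cyclic hemiketal 8 (not isolated)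
Conditions: oxalic acid (cat.), 4 Å molecular sieves, CH2Cl2, rt
Reagents that add atoms: none
Why: Acid-catalysed cyclodehydration of a gamma-hydroxy beta-keto ester (five-ring hemiketal, then loss of water into conjugation with the ester) is the usual entry to tetrahydrofuran-2-ylideneacetates; it closes O1–C7a, should favour the E isomer, and is mild enough for the tertiary silyl ether.

Step 5
Reactants: 9 methyl (2E)-2-{(5S)-5-[2-(triethylsilyloxy)propan-2-yl]oxolan-2-ylidene}acetate
Product: 11 (5S)-2-[(Z)-2-methoxy-2-(trimethylsilyloxy)ethenyl]-5-[2-(triethylsilyloxy)propan-2-yl]-4,5-dihydrofuran, via lithium dienolate 10 (not isolated)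
Conditions: LiN(i-Pr)2 (1.1 equiv), THF, −78 °C; Me3SiCl, −78 → 0 °C; pentane, filtration under Ar; used crude
Reagents that add atoms: chlorotrimethylsilane, C[Si](C)(C)Cl
Why: Kinetic gamma-deprotonation of a beta-alkoxy enoate at the ring CH2 that lies cis to the ester, followed by O-silylation of the dienolate, is the way 3-alkoxycrotonates are converted into 1-alkoxy-1-silyloxy-3-alkoxybutadienes.

Step 6
Reactants: 12 3-phenylprop-2-ynal
Product: 13 (4,4-dibromobut-3-en-1-yn-1-yl)benzene
Conditions: CBr4 (2 equiv), PPh3 (4 equiv), CH2Cl2, 0 °C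
Reagents that add atoms: carbon tetrabromide, BrC(Br)(Br)Br
Why: Corey–Fuchs dibromoolefination (Wittig-type reaction of Ph3P=CBr2) of a non-enolisable ynal.

Step 7
Reactants: 13 (4,4-dibromobut-3-en-1-yn-1-yl)benzene
Product: 15 methyl 5-phenylpenta-2,4-diynoate, via lithium phenylbutadiynide 14 (not isolated)
Conditions: n-BuLi (2.1 equiv), THF, −78 °C; ClCO2Me, −78 °C → rt
Reagents that add atoms: methyl chloroformate, COC(=O)Cl
Why: In the second stage of the Corey–Fuchs sequence, Br/Li exchange, loss of LiBr and deprotonation give the lithium diynide, which methyl chloroformate acylates at carbon; no propiolate is exposed to the nucleophilic amines of a copper-mediated diyne coupling.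

Step 8
Reactants: 11 (5S)-2-[(Z)-2-methoxy-2-(trimethylsilyloxy)ethenyl]-5-[2-(triethylsilyloxy)propan-2-yl]-4,5-dihydrofuran; 15 methyl 5-phenylpenta-2,4-diynoate
Product: 18 methyl (2S)-6-hydroxy-4-(phenylethynyl)-2-[2-(triethylsilyloxy)propan-2-yl]-2,3-dihydrobenzofuran-5-carboxylate, via cycloadduct 16 (not isolated), via aryl trimethylsilyl ether 17 (not isolated)
Conditions: 11 (1.5 equiv), 15, PhMe, 100 °C, sealed tube, Ar; then K2CO3 (cat.), MeOH, rt
Reagents that add atoms: none
Why: Diene 11 is a cyclic 1-alkoxy-1-silyloxy-3-alkoxybutadiene whose three oxygens all push electron density to C3a, and the LUMO of 15 is largest at the carbon beta to the ester, so a concerted but strongly asynchronous normal-demand [4+2] should form C3a–C4 ahead of C5–C6 and place the phenylethynyl group on C4 and the ester on C5. The closest known reaction type is the Diels–Alder benzannulation of acyclic 1,1,3-trioxygenated butadienes with alkynoates to give resorcylates. The one new ring, the six-membered carbocycle, closes by intermolecular suprafacial cycloaddition on the s-cis C6=C7–C7a=C3a unit, in which C3 is an outward (E) substituent on C3a and does not block approach. Adduct 16 is a skipped cyclohexadiene with C3a–H placed 1,4 to the mixed ketal at C6, so it should lose methanol to give 17, which catalytic K2CO3 in methanol cleaves to phenol 18 without touching the tertiary triethylsilyl ether. No lasting stereocentre is made, since C3a and C6 of 16 become aromatic carbons, and C2 lies outside the reacting pi system and keeps its S configuration. The step needs regioselectivity, secured by the matched donor and acceptor polarisation, and site selectivity between the two alkynes, secured because only the proximal alkyne is directly conjugated to the ester while the distal one ends in the bulkier phenyl group.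

Step 9
Reactants: 18 methyl (2S)-6-hydroxy-4-(phenylethynyl)-2-[2-(triethylsilyloxy)propan-2-yl]-2,3-dihydrobenzofuran-5-carboxylate
Product: 20 (2S)-5-(hydroxymethyl)-4-(phenylethynyl)-2-[2-(triethylsilyloxy)propan-2-yl]-2,3-dihydrobenzofuran-6-ol, via C5 aldehyde 19 (not isolated)
Conditions: i-Bu2AlH (4 equiv), CH2Cl2, −78 → 0 °C; aq potassium sodium tartrate
Reagents that add atoms: none
Why: Hydride reduction of a salicylate ester to the o-hydroxybenzyl alcohol, with excess reagent because the phenol is first taken up as its aluminium phenoxide; at or below 0 °C i-Bu2AlH should neither hydroaluminate the diarylalkyne nor drive the benzylic aluminate on to the methyl compound.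

Step 10
Reactants: 20 (2S)-5-(hydroxymethyl)-4-(phenylethynyl)-2-[2-(triethylsilyloxy)propan-2-yl]-2,3-dihydrobenzofuran-6-ol
Product: 21 tert-butyl (2S)-5-(hydroxymethyl)-4-(phenylethynyl)-2-[2-(triethylsilyloxy)propan-2-yl]-2,3-dihydrobenzofuran-6-yl carbonate
Conditions: Boc2O (1.05 equiv), i-Pr2NEt, 4-dimethylaminopyridine (cat.), CH2Cl2, 0 °C
Reagents that add atoms: di-tert-butyl dicarbonate, CC(C)(C)OC(=O)OC(=O)OC(C)(C)C
Why: Amine-mediated carbonate formation goes to the more acidic phenol, and if the group ended up on the benzylic oxygen instead, the same quinone methide would still arise in step 11, so the site of acylation is not critical.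

Step 11
Reactants: 21 tert-butyl (2S)-5-(hydroxymethyl)-4-(phenylethynyl)-2-[2-(triethylsilyloxy)propan-2-yl]-2,3-dihydrobenzofuran-6-yl carbonate; 22 (2-methylprop-1-en-1-yl)magnesium bromide
Product: 25 (2S)-5-(3-methylbut-2-en-1-yl)-4-(phenylethynyl)-2-[2-(triethylsilyloxy)propan-2-yl]-2,3-dihydrobenzofuran-6-ol, via benzylic carbonate phenoxide 23 (not isolated), via o-quinone methide 24 (not isolated)
Conditions: 22 (3.5 equiv, THF solution), THF, −78 °C → rt; aq NH4Cl
Reagents that add atoms: none
Why: Anionic o-quinone methide generation and capture, a known acid-free route to o-prenylphenols: the first equivalent of 22 deprotonates the CH2OH group, the Boc group moves from the C6 oxygen to the benzylic oxygen (23), the freed phenoxide expels tert-butyl carbonate to give 24, and a further equivalent of 22 adds 1,4 to the exocyclic CH2 with rearomatisation.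

Step 12
Reactants: 25 (2S)-5-(3-methylbut-2-en-1-yl)-4-(phenylethynyl)-2-[2-(triethylsilyloxy)propan-2-yl]-2,3-dihydrobenzofuran-6-ol
Product: 26 (2S)-5-(3-methylbut-2-en-1-yl)-4-[(Z)-2-phenylethenyl]-2-[2-(triethylsilyloxy)propan-2-yl]-2,3-dihydrobenzofuran-6-ol
Conditions: H2 (1 atm, stopped after 1 equiv), Pd/CaCO3 poisoned with Pb(OAc)2 (Lindlar catalyst), quinoline, EtOAc, rt, dark
Reagents that add atoms: none
Why: Lindlar semi-hydrogenation delivers both hydrogens to one face of the diarylalkyne and so gives the Z-stilbene, while the trisubstituted prenyl alkene is not reduced on the poisoned catalyst.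

Step 13
Reactants: 26 (2S)-5-(3-methylbut-2-en-1-yl)-4-[(Z)-2-phenylethenyl]-2-[2-(triethylsilyloxy)propan-2-yl]-2,3-dihydrobenzofuran-6-ol
Product: 27 (2S)-2-(2-hydroxypropan-2-yl)-5-(3-methylbut-2-en-1-yl)-4-[(Z)-2-phenylethenyl]-2,3-dihydrobenzofuran-6-ol (CNP0181338.1)
Conditions: n-Bu4NF (2.5 equiv), THF, 0 °C → rt, dark; water
Reagents that add atoms: none
Why: Fluoride cleavage of the tertiary triethylsilyl ether runs under non-acidic conditions, so the o-prenylphenol should not close to a chroman and the Z-alkene should not isomerise.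

Compound list
1 | methyl (2S)-oxirane-2-carboxylate | COC(=O)[C@@H]1CO1 | starting material
2 | 1-[(2S)-oxiran-2-yl]ethanone (not isolated) | CC(=O)[C@@H]1CO1 | intermediate
3 | 2-[(2S)-oxiran-2-yl]propan-2-ol | CC(C)(O)[C@@H]1CO1 | intermediate
4 | triethyl({2-[(2S)-oxiran-2-yl]propan-2-yl}oxy)silane | CC[Si](CC)(CC)OC(C)(C)[C@@H]1CO1 | intermediate
5 | methyl acetoacetate | COC(=O)CC(C)=O | starting material
6 | dilithium dianion of methyl acetoacetate (not isolated) | [Li+].[Li+].C=C([O-])C=C([O-])OC | intermediate
7 | methyl (6S)-6-hydroxy-7-methyl-3-oxo-7-(triethylsilyloxy)octanoate | COC(=O)CC(=O)CC[C@H](O)C(C)(C)O[Si](CC)(CC)CC | intermediate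
8 | methyl 2-{(5S)-2-hydroxy-5-[2-(triethylsilyloxy)propan-2-yl]oxolan-2-yl}acetate, both epimers at the hemiketal carbon (not isolated) | COC(=O)CC1(O)CC[C@@H](C(C)(C)O[Si](CC)(CC)CC)O1 | intermediate
9 | methyl (2E)-2-{(5S)-5-[2-(triethylsilyloxy)propan-2-yl]oxolan-2-ylidene}acetate | COC(=O)/C=C1\CC[C@@H](C(C)(C)O[Si](CC)(CC)CC)O1 | intermediate
10 | lithium dienolate of 9 (not isolated) | [Li+].CO/C([O-])=C/C1=CC[C@@H](C(C)(C)O[Si](CC)(CC)CC)O1 | intermediate
11 | (5S)-2-[(Z)-2-methoxy-2-(trimethylsilyloxy)ethenyl]-5-[2-(triethylsilyloxy)propan-2-yl]-4,5-dihydrofuran | CO/C(O[Si](C)(C)C)=C/C1=CC[C@@H](C(C)(C)O[Si](CC)(CC)CC)O1 | intermediate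
12 | 3-phenylprop-2-ynal | O=CC#Cc1ccccc1 | starting material
13 | (4,4-dibromobut-3-en-1-yn-1-yl)benzene | BrC(Br)=CC#Cc1ccccc1 | intermediate
14 | lithium 4-phenylbuta-1,3-diyn-1-ide (not isolated) | [Li]C#CC#Cc1ccccc1 | intermediate
15 | methyl 5-phenylpenta-2,4-diynoate | COC(=O)C#CC#Cc1ccccc1 | intermediate
16 | methyl (2S)-6-methoxy-4-(phenylethynyl)-2-[2-(triethylsilyloxy)propan-2-yl]-6-(trimethylsilyloxy)-2,3,3a,6-tetrahydrobenzofuran-5-carboxylate, mixture at C3a and C6 (not isolated) | COC(=O)C1=C(C#Cc2ccccc2)C2C[C@@H](C(C)(C)O[Si](CC)(CC)CC)OC2=CC1(OC)O[Si](C)(C)C | intermediate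
17 | methyl (2S)-4-(phenylethynyl)-2-[2-(triethylsilyloxy)propan-2-yl]-6-(trimethylsilyloxy)-2,3-dihydrobenzofuran-5-carboxylate (not isolated) | COC(=O)c1c(O[Si](C)(C)C)cc2c(c1C#Cc1ccccc1)C[C@@H](C(C)(C)O[Si](CC)(CC)CC)O2 | intermediate
18 | methyl (2S)-6-hydroxy-4-(phenylethynyl)-2-[2-(triethylsilyloxy)propan-2-yl]-2,3-dihydrobenzofuran-5-carboxylate | COC(=O)c1c(O)cc2c(c1C#Cc1ccccc1)C[C@@H](C(C)(C)O[Si](CC)(CC)CC)O2 | intermediate
19 | (2S)-6-hydroxy-4-(phenylethynyl)-2-[2-(triethylsilyloxy)propan-2-yl]-2,3-dihydrobenzofuran-5-carbaldehyde, present as its aluminium phenoxide (not isolated) | O=Cc1c(O)cc2c(c1C#Cc1ccccc1)C[C@@H](C(C)(C)O[Si](CC)(CC)CC)O2 | intermediate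
20 | (2S)-5-(hydroxymethyl)-4-(phenylethynyl)-2-[2-(triethylsilyloxy)propan-2-yl]-2,3-dihydrobenzofuran-6-ol | OCc1c(O)cc2c(c1C#Cc1ccccc1)C[C@@H](C(C)(C)O[Si](CC)(CC)CC)O2 | intermediate
21 | tert-butyl (2S)-5-(hydroxymethyl)-4-(phenylethynyl)-2-[2-(triethylsilyloxy)propan-2-yl]-2,3-dihydrobenzofuran-6-yl carbonate | OCc1c(OC(=O)OC(C)(C)C)cc2c(c1C#Cc1ccccc1)C[C@@H](C(C)(C)O[Si](CC)(CC)CC)O2 | intermediate
22 | (2-methylprop-1-en-1-yl)magnesium bromide | CC(C)=C[Mg]Br | starting material
23 | bromomagnesium phenoxide of the C5 benzylic tert-butyl carbonate (not isolated) | CC(C)(C)OC(=O)OCc1c(O[Mg]Br)cc2c(c1C#Cc1ccccc1)C[C@@H](C(C)(C)O[Si](CC)(CC)CC)O2 | intermediate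
24 | (2S)-5-methylidene-4-(phenylethynyl)-2-[2-(triethylsilyloxy)propan-2-yl]-2,3-dihydrobenzofuran-6(5H)-one (not isolated) | C=C1C(=O)C=C2O[C@H](C(C)(C)O[Si](CC)(CC)CC)CC2=C1C#Cc1ccccc1 | intermediate
25 | (2S)-5-(3-methylbut-2-en-1-yl)-4-(phenylethynyl)-2-[2-(triethylsilyloxy)propan-2-yl]-2,3-dihydrobenzofuran-6-ol | CC(C)=CCc1c(O)cc2c(c1C#Cc1ccccc1)C[C@@H](C(C)(C)O[Si](CC)(CC)CC)O2 | intermediate
26 | (2S)-5-(3-methylbut-2-en-1-yl)-4-[(Z)-2-phenylethenyl]-2-[2-(triethylsilyloxy)propan-2-yl]-2,3-dihydrobenzofuran-6-ol | CC(C)=CCc1c(O)cc2c(c1/C=C\c1ccccc1)C[C@@H](C(C)(C)O[Si](CC)(CC)CC)O2 | intermediate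
27 | (2S)-2-(2-hydroxypropan-2-yl)-5-(3-methylbut-2-en-1-yl)-4-[(Z)-2-phenylethenyl]-2,3-dihydrobenzofuran-6-ol | CC(C)=CCc1c(O)cc2c(c1/C=C\c1ccccc1)C[C@@H](C(C)(C)O)O2 | target

Total step count: 13
Longest linear sequence: 11 steps (steps 1–5 and 8–13; steps 6 and 7 form the short second branch)

Steps most likely to fail

Step 8. The very electron-rich diene may decay by protonation or oligomerise before it meets the dienophile. Attack may also occur at the distal alkyne or at the delta carbon of the diyne, and [2+2] addition across the ketene acetal may compete. The fallback keeps the diene and the two ring-forming bonds but removes the second alkyne from the dienophile. It sets out from 11 and uses methyl 3-bromoprop-2-ynoate F1 (methyl propiolate, N-bromosuccinimide, AgNO3 cat., acetone) in place of 15. This smaller, more electrophilic alkynoate has one reactive site and should add at or slightly above room temperature to give the bromo cycloadduct F2. F2 should lose methanol to give the bromoaryl trimethylsilyl ether F3, which is desilylated with K2CO3 (cat.) in MeOH to the 4-bromo salicylate F4. Sonogashira coupling of F4 with phenylacetylene (PdCl2(PPh3)2, CuI, Et3N, DMF, 70 °C), helped by the ortho ester, comes back to the route at 18.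

Step 3. Opening next to the quaternary carbon may be slow, BF3 may consume the dianion, and triethylsilyl may migrate from the tertiary oxygen to the new secondary oxygen, which would lead to the six-membered ether. The fallback forms C3–C3a with a soft nucleophile whose adduct traps the alkoxide at once. From 4, dimethyl malonate and NaOMe in MeOH at reflux should open the epoxide at CH2, and the alkoxide should lactonise directly to the alpha-carbomethoxy lactone F5. Krapcho demethoxycarbonylation (LiCl, wet DMSO, 140 °C) should give the (S)-gamma-lactone F6. Addition of the lithium enolate of methyl acetate (LiN(i-Pr)2, MeOAc, THF, −78 °C) to the lactone carbonyl should give the beta-keto ester. In this adduct the acidic C7 methylene neutralises the released alkoxide, and the route is rejoined at 7.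

Step 12. Hydrogen uptake at the alkyne, which is flanked on both ortho positions, may be sluggish. Over-reduction to the saturated bridge and Z to E isomerisation on the metal surface are the other risks. The fallback replaces heterogeneous hydrogenation by stoichiometric syn hydrometalation and protonolysis, which cannot add a second pair of hydrogens. From 25, dicyclohexylborane (2.5 equiv, THF, 0 °C → rt) should boryl-protect the phenol and add H–B across the alkyne faster than across the trisubstituted prenyl alkene, giving the O-boryl alkenylborane F7. The regiochemistry of this addition does not matter. Protonolysis with acetic acid (rt), which replaces the alkenyl C–B bond with retention and frees the phenol, comes back to the route at 26.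

Further compounds
F1 | step 8 | methyl 3-bromoprop-2-ynoate | COC(=O)C#CBr
F2 | step 8 | methyl (2S)-4-bromo-6-methoxy-2-[2-(triethylsilyloxy)propan-2-yl]-6-(trimethylsilyloxy)-2,3,3a,6-tetrahydrobenzofuran-5-carboxylate | COC(=O)C1=C(Br)C2C[C@@H](C(C)(C)O[Si](CC)(CC)CC)OC2=CC1(OC)O[Si](C)(C)C
F3 | step 8 | methyl (2S)-4-bromo-2-[2-(triethylsilyloxy)propan-2-yl]-6-(trimethylsilyloxy)-2,3-dihydrobenzofuran-5-carboxylate | COC(=O)c1c(O[Si](C)(C)C)cc2c(c1Br)C[C@@H](C(C)(C)O[Si](CC)(CC)CC)O2
F4 | step 8 | methyl (2S)-4-bromo-6-hydroxy-2-[2-(triethylsilyloxy)propan-2-yl]-2,3-dihydrobenzofuran-5-carboxylate | COC(=O)c1c(O)cc2c(c1Br)C[C@@H](C(C)(C)O[Si](CC)(CC)CC)O2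
F5 | step 3 | methyl (5S)-2-oxo-5-[2-(triethylsilyloxy)propan-2-yl]oxolane-3-carboxylate | COC(=O)C1C[C@@H](C(C)(C)O[Si](CC)(CC)CC)OC1=O
F6 | step 3 | (5S)-5-[2-(triethylsilyloxy)propan-2-yl]oxolan-2-one | O=C1CC[C@@H](C(C)(C)O[Si](CC)(CC)CC)O1
F7 | step 12 | (2S)-6-(dicyclohexylboryloxy)-4-[(Z)-2-(dicyclohexylboryl)-2-phenylethenyl]-5-(3-methylbut-2-en-1-yl)-2-[2-(triethylsilyloxy)propan-2-yl]-2,3-dihydrobenzofuran | CC(C)=CCc1c(OB(C2CCCCC2)C2CCCCC2)cc2c(c1/C=C(\c1ccccc1)B(C1CCCCC1)C1CCCCC1)C[C@@H](C(C)(C)O[Si](CC)(CC)CC)O2
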